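The route rests on disconnecting the ester between its carbonyl carbon C1 and the α-methylene C2 of the docosanoyl chain. The feature exploited is that C2–C3 is an unbranched CH2–CH2 unit, the retron of a terminal C=C, so C1 can be attached by anti-Markovnikov hydroesterification. In one operation, palladium-catalysed alkoxycarbonylation with a formate as CO-free ester donor joins 1-henicosene to 2-(4-hydroxyphenyl)ethyl formate, which already carries C1, both ester oxygens and the unprotected para-hydroxyphenyl (benzene) ring. The precursors therefore show no acyl chain: an alkene and a formate whose formyl C–H is formally added across the double bond, all atoms of both ending up in the target.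

Key step: step 2

Assumption: the target has no stereocentre and no stereogenic double bond, so no stereocontrol is needed; 1-henicosene is taken as a catalogue α-olefin.

Step 1
Reactants: 1 tyrosol, 4-(2-hydroxyethyl)phenol
Product: 2 2-(4-hydroxyphenyl)ethyl formate
Conditions: HCO2H (98%, neat, 10 equiv), 50 °C; evaporation, PhMe azeotrope, cold aq. NaHCO3 wash
Reagents that add atoms: formic acid, O=CO
Why: Autocatalytic Fischer esterification (O-formylation) in neat formic acid should convert only the primary aliphatic hydroxyl, because aryl formates are not favoured at this equilibrium and any trace is cleaved by the bicarbonate wash; water is the only co-product.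

Step 2
Reactants: 2 2-(4-hydroxyphenyl)ethyl formate (2.5 equiv); 3 1-henicosene
Product: 5 2-(4-hydroxyphenyl)ethyl docosanoate, via carbon monoxide 4 (not isolated), via tyrosol 1 (not isolated)
Conditions: Pd(dba)2 (1 mol%), 1,2-bis(di-tert-butylphosphinomethyl)benzene (dtbpx, 4 mol%), MsOH (8 mol%), PhMe, sealed pressure vessel, 100 °C; aq. NaHCO3 work-up, chromatography
Reagents that add atoms: none
Why: MsOH should protonate Pd(0)/dtbpx to a cationic Pd–H that adds to the terminal C=C of 3 and chain-walks reversibly, while the same acidic palladium system decarbonylates formate 2 in the closed vessel to carbon monoxide 4 and tyrosol 1; CO then inserts into the unhindered primary Pd–CH2 bond, which creates the bond between C2 and the carbonyl carbon C1, and the linear acyl-palladium is cleaved by the primary hydroxyl of 1 with return of Pd–H. The closest known reaction type is the palladium/diphosphine/sulfonic acid-catalysed alkoxycarbonylation (hydroesterification) of alkenes with alkyl formates as CO-free ester donors, an isomerising and linear-selective process. No ring is closed and no stereocentre is formed; both pieces released from 2 are taken up again, so the sum is addition of the formyl C–H of 2 across the olefin, and the surplus of 2 only keeps up the CO supply and is removed by chromatography, together with the tyrosol it releases, from the far less polar product. The step needs anti-Markovnikov (linear, not 2-methyl-branched) regioselectivity, which the monosubstituted, unbranched alkene terminus secures together with the bulky di-tert-butylphosphino groups, since only the primary alkyl at the chain end is carbonylated and alcoholysed at a useful rate and internal henicosenes formed by isomerisation funnel back to it. It also needs acylation of the aliphatic and not the phenolic oxygen, secured by the much higher nucleophilicity of the primary alcohol toward the acyl-palladium under acidic conditions, while the excess diphosphine buffers the sulfonic acid so that Friedel–Crafts alkylation of the phenol ring by the olefin should remain minor.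

Compound list
1 | tyrosol, 4-(2-hydroxyethyl)phenol | OCCc1ccc(O)cc1 | starting material
2 | 2-(4-hydroxyphenyl)ethyl formate | O=COCCc1ccc(O)cc1 | intermediate
3 | 1-henicosene (henicos-1-ene) | CCCCCCCCCCCCCCCCCCCC=C | starting material
4 | carbon monoxide | [C-]#[O+] | intermediate
5 | 2-(4-hydroxyphenyl)ethyl docosanoate | CCCCCCCCCCCCCCCCCCCCCC(=O)OCCc1ccc(O)cc1 | target

Total step count: 2
Longest linear sequence: 2 steps (1 → 2 → 5)

Steps most likely to fail (the route has only two steps, so both are ranked):

Step 2 (key step). Decarbonylation of the formate may be too slow at near-stoichiometric loading to sustain the carbonylation. The electron-rich phenol ring may also undergo acid-promoted Friedel–Crafts alkylation by the olefin, or acylation may occur at the phenolic oxygen. The fallback sets out from 3 and forms the C2–C1 bond on the olefin alone, with no phenol present. Olefin 3 would be methoxycarbonylated under CO gas (Pd(dba)2, dtbpx, MsOH, CO 20 bar, MeOH/PhMe, 90 °C), the standard isomerising alkoxycarbonylation, to give methyl docosanoate F1. F1 would then be transesterified with tyrosol 1 using immobilised Candida antarctica lipase B (Novozym 435, 2-methyl-2-butanol, 60 °C, 5 Å sieves to trap methanol). The lipase should acylate only the primary hydroxyl, and the route is rejoined at 5.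

Step 1. Esterification may stop short at equilibrium, the labile formyl group may be lost by hydrolysis during isolation, or the phenol may be partly formylated. The fallback removes the need for a pre-installed formyl group. It sets out from 1, which would be combined directly with 3 in a three-component hydroalkoxycarbonylation under CO gas (Pd(dba)2, dtbpx, MsOH, CO 20–30 bar, PhMe, 90 °C, 1.5 equiv of 1). The carbonyl carbon then comes from gaseous CO and the acyl-palladium is intercepted by the primary hydroxyl of 1. This comes back to the route at 5 and makes no new compound (F0).

Further compounds
F1 | step 2 | methyl docosanoate | CCCCCCCCCCCCCCCCCCCCCC(=O)OC
F0 | step 1 | none | none
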